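Abbreviations: TBS = tert-butyldimethylsilyl, Bn = benzyl, Ar = 4-(TBSO)C6H4.
Assumption: a lithium salt of a product that is only protonated on work-up is not numbered separately. The cyclobutenone and dienone intermediates 12, 21, 22 and 24 are racemic at a centre that is destroyed later, so their SMILES carry no tag there.
Bookkeeping: where more than one molecule of a numbered reactant ends up in the product (steps 3 and 10), the further equivalents are also entered under "Reagents that add atoms".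

**Retrosynthetic overview**
- Target ⇐ cleavage of three aryl silyl ethers ⇐ triple cis-semihydrogenation of a tris(epoxy-ynoate) ⇐ three-fold acylation of a terphenyl triol whose fourth central oxygen is a silyl ether.
- Side-chain acid ⇐ methyl (R)-2-chloropropanoate (from L-lactic acid) + methyl propiolate: anti addition to the α-chloroaldehyde, then epoxide closure with inversion. This is the only source of chirality.
- Central benzene ring ⇐ 4π ring opening / 6π electrocyclisation of a 4-alkenyl-4-silyloxycyclobutenone, which delivers one central oxygen already differentiated as its silyl ether.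
- Cyclobutenone ⇐ 3-aryl-4-benzyloxycyclobutenedione (from squaric acid) + a β-benzyloxy-α-arylvinyllithium (from the aryl aldehyde by Wittig reaction and bromination/dehydrobromination).
- Ring order: the oxirane is closed first on the side chain; the cyclobutene ring is bought in squaric acid and opened; the central benzene ring is formed by the electrocyclisation; both outer benzene rings are bought.

**Route**

Step 1
Reactants: 1 methyl (R)-2-chloropropanoate; 2 methyl prop-2-ynoate
Product: 5 methyl (4S,5R)-5-chloro-4-hydroxyhex-2-ynoate, via (R)-2-chloropropanal 3 (not isolated), via methyl 3-lithioprop-2-ynoate 4 (not isolated)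
Conditions: 1, i-Bu2AlH (1.05 equiv), CH2Cl2, −78 °C, aq. KNaC4H4O6 work-up, cold dried solution of 3; added to 4 [2 (2.2 equiv), LiN(SiMe3)2, THF, −78 °C]; AcOH quench at −78 °C; chromatography
Reagents that add atoms: none
Why: Half-reduction of the ester gives the configurationally intact α-chloroaldehyde, and lithium acetylide 1,2-addition under Cornforth (polar Felkin–Anh) control, anti to the C–Cl bond, sets C4 as S relative to the bought C5 centre; the minor syn isomer is removed by chromatography.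

Step 2
Reactants: 5 methyl (4S,5R)-5-chloro-4-hydroxyhex-2-ynoate
Product: 6 (4S,5S)-4,5-epoxyhex-2-ynoic acid
Conditions: LiOH·H2O (2.5 equiv), THF/H2O, 0 °C; then 1 M H3PO4 to pH 3, NaCl, EtOAc extraction at 0 °C; used fresh
Reagents that add atoms: lithium hydroxide, [Li+].[OH-]
Why: The alkoxide displaces chloride in an intramolecular Williamson SN2 reaction with inversion at C5 (anti chlorohydrin gives the trans (4S,5S)-oxirane, C4 untouched) while hydroxide saponifies the ynoate ester in the same pot.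

Step 3
Reactants: 7 squaric acid; 8 benzyl alcohol (2.5 equiv)
Product: 9 dibenzyl squarate
Conditions: toluene, reflux, Dean–Stark
Reagents that add atoms: benzyl alcohol 8 second equivalent, OCc1ccccc1
Why: Azeotropic Fischer-type esterification of the vinylogous diacid takes up two molecules of benzyl alcohol, as in the preparation of the common dialkyl squarates.

Step 4
Reactants: 9 dibenzyl squarate; 10 (4-bromophenoxy)(tert-butyl)dimethylsilane
Product: 13 3-(benzyloxy)-4-{4-[(tert-butyldimethylsilyl)oxy]phenyl}cyclobut-3-ene-1,2-dione, via aryllithium 11 (not isolated), via lithium cyclobutenolate adduct 12 (not isolated)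
Conditions: 10, n-BuLi, THF, −78 °C; then 9, −78 °C; then (CF3CO)2O, −78 °C → rt
Reagents that add atoms: none
Why: Lithium–bromine exchange and 1,2-addition to one squarate carbonyl, then trifluoroacetylation, ionisation and loss of one benzyl group, transpose the carbonyl to give the aryl cyclobutenedione (Liebeskind–Moore protocol).

Step 5
Reactants: 14 4-[(tert-butyldimethylsilyl)oxy]benzaldehyde; 15 (benzyloxymethyl)triphenylphosphonium chloride
Product: 17 1-[2-(benzyloxy)ethenyl]-4-[(tert-butyldimethylsilyl)oxy]benzene (E/Z mixture), via benzyloxymethylene ylide 16 (not isolated)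
Conditions: 15, NaN(SiMe3)2, THF, 0 °C; then 14, 0 °C → rt
Reagents that add atoms: none
Why: Wittig olefination with an alkoxymethylene ylide gives the enol ether, whose E/Z ratio is irrelevant because the next step erases it.

Step 6
Reactants: 17 1-[2-(benzyloxy)ethenyl]-4-[(tert-butyldimethylsilyl)oxy]benzene
Product: 19 1-[(Z)-2-(benzyloxy)-1-bromoethenyl]-4-[(tert-butyldimethylsilyl)oxy]benzene, via vicinal dibromide 18 (not isolated)
Conditions: Br2, CH2Cl2, −78 °C; then Et3N, −78 °C → rt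
Reagents that add atoms: bromine, BrBr
Why: Bromine addition to the enol ether followed by dehydrobromination through the oxocarbenium ion (loss of the benzylic proton) gives the β-bromo enol ether, with Br cis to OBn favoured as in the known 2-bromovinyl ether preparations.

Step 7
Reactants: 13 3-(benzyloxy)-4-Ar-cyclobut-3-ene-1,2-dione; 19 1-[(Z)-2-(benzyloxy)-1-bromoethenyl]-4-[(tert-butyldimethylsilyl)oxy]benzene
Product: 22 3-(benzyloxy)-4-[(Z)-2-(benzyloxy)-1-Ar-ethenyl]-4-[(tert-butyldimethylsilyl)oxy]-2-Ar-cyclobut-2-en-1-one (racemic), via alkenyllithium 20 (not isolated), via lithium alkoxide 21 (not isolated)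
Conditions: 19, t-BuLi (2 equiv), THF, −78 °C; then 13, −78 °C; then TBSOTf, −78 → −20 °C
Reagents that add atoms: tert-butyldimethylsilyl trifluoromethanesulfonate, CC(C)(C)[Si](C)(C)OS(=O)(=O)C(F)(F)F
Why: Lithium–bromine exchange with retention gives the O-chelated cis-β-alkoxyvinyllithium, which adds 1,2 to the more electrophilic carbonyl (the one next to the benzyloxy-bearing carbon, not the vinylogous ester), and the tertiary alkoxide is silylated in situ.

Step 8
Reactants: 22 3-(benzyloxy)-4-[(Z)-2-(benzyloxy)-1-Ar-ethenyl]-4-[(tert-butyldimethylsilyl)oxy]-2-Ar-cyclobut-2-en-1-one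
Product: 25 3,6-bis(benzyloxy)-4-[(tert-butyldimethylsilyl)oxy]-2,5-bis{4-[(tert-butyldimethylsilyl)oxy]phenyl}phenol, via dienylketene 23 (not isolated), via cyclohexadienone 24 (not isolated)
Conditions: toluene (degassed, 0.02 M), 110 °C
Reagents that add atoms: none
Why: Thermal 4π-electrocyclic ring opening (silyloxy group rotating outward), 6π-electrocyclisation of the dienylketene and tautomerisation (Moore rearrangement) build the hexasubstituted benzene with both aryl groups para and one of the four oxygens already silylated; the racemic centre is destroyed.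

Step 9
Reactants: 25 3,6-bis(benzyloxy)-4-[(tert-butyldimethylsilyl)oxy]-2,5-bis{4-[(tert-butyldimethylsilyl)oxy]phenyl}phenol
Product: 26 5-[(tert-butyldimethylsilyl)oxy]-3,6-bis{4-[(tert-butyldimethylsilyl)oxy]phenyl}benzene-1,2,4-triol
Conditions: H2 (1 atm), 10% Pd/C, EtOAc, rt; filtered under Ar, used at once
Reagents that add atoms: none
Why: Hydrogenolysis removes both benzyl ethers while the aryl silyl ethers are inert; the air-sensitive triol is acylated immediately.

Step 10
Reactants: 26 5-O-TBS-3,6-bis-Ar-benzene-1,2,4-triol; 6 trans-4S,5S-epoxyhex-2-ynoic acid (3 equiv)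
Product: 27 5-[(tert-butyldimethylsilyl)oxy]-3,6-bis{4-[(tert-butyldimethylsilyl)oxy]phenyl}benzene-1,2,4-triyl tris[(4S,5S)-4,5-epoxyhex-2-ynoate]
Conditions: 6 (3.6 equiv charged, three molecules incorporated per molecule of 26), i-PrN=C=N-i-Pr (3.8 equiv), DMAP (0.3 equiv), CH2Cl2, −20 → 0 °C, Ar
Reagents that add atoms: acid 6 second equivalent, C[C@@H]1O[C@H]1C#CC(=O)O; acid 6 third equivalent, OC(=O)C#C[C@@H]1O[C@H]1C
Why: Three-fold Steglich esterification puts one molecule of acid 6 on each of the three free phenols; the acid cannot lactonise or isomerise, and any O-to-O silyl or acyl shift is degenerate because the four central oxygens are symmetry-equivalent.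

Step 11
Reactants: 27 tris[(4S,5S)-4,5-epoxyhex-2-ynoate] of the mono-silylated core
Product: 28 5-[(tert-butyldimethylsilyl)oxy]-3,6-bis{4-[(tert-butyldimethylsilyl)oxy]phenyl}benzene-1,2,4-triyl tris[(2Z,4S,5S)-4,5-epoxyhex-2-enoate]
Conditions: H2 (1 atm), Pd/CaCO3 poisoned with Pb(OAc)2, quinoline, EtOAc, 0 °C, stopped after 3 equiv H2
Reagents that add atoms: none
Why: Lindlar syn-semihydrogenation converts each ynoate into the Z-enoate without touching the oxirane stereocentres.

Step 12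
Reactants: 28 tris[(2Z,4S,5S)-4,5-epoxyhex-2-enoate] of the mono-silylated core
Product: 29 5-hydroxy-3,6-bis(4-hydroxyphenyl)benzene-1,2,4-triyl tris[(2Z,4S,5S)-4,5-epoxyhex-2-enoate] (CNP0278429.1)
Conditions: Bu4NF/AcOH (1:1.2, 3.6 equiv), THF, 0 °C
Reagents that add atoms: none
Why: Buffered fluoride desilylation cleaves the three aryl silyl ethers while the aryl esters, Z-enoates and oxiranes survive, and acyl migration on the symmetric core cannot give a regioisomer.

**Compound list**
1 | methyl (R)-2-chloropropanoate | C[C@@H](Cl)C(=O)OC | starting material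
2 | methyl prop-2-ynoate (methyl propiolate) | C#CC(=O)OC | starting material
3 | (R)-2-chloropropanal | C[C@@H](Cl)C=O | intermediate (not isolated)
4 | methyl 3-lithioprop-2-ynoate | [Li]C#CC(=O)OC | intermediate (not isolated)
5 | methyl (4S,5R)-5-chloro-4-hydroxyhex-2-ynoate | C[C@@H](Cl)[C@@H](O)C#CC(=O)OC | intermediate
6 | (4S,5S)-4,5-epoxyhex-2-ynoic acid, i.e. 3-[(2S,3S)-3-methyloxiran-2-yl]prop-2-ynoic acid | C[C@@H]1O[C@H]1C#CC(=O)O | intermediate
7 | squaric acid (3,4-dihydroxycyclobut-3-ene-1,2-dione) | O=C1C(O)=C(O)C1=O | starting material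
8 | benzyl alcohol | OCc1ccccc1 | starting material
9 | dibenzyl squarate, 3,4-bis(benzyloxy)cyclobut-3-ene-1,2-dione | O=C1C(=O)C(OCc2ccccc2)=C1OCc1ccccc1 | intermediate
10 | (4-bromophenoxy)(tert-butyl)dimethylsilane | CC(C)(C)[Si](C)(C)Oc1ccc(Br)cc1 | starting material
11 | {4-[(tert-butyldimethylsilyl)oxy]phenyl}lithium | [Li]c1ccc(O[Si](C)(C)C(C)(C)C)cc1 | intermediate (not isolated)
12 | lithium 2,3-bis(benzyloxy)-1-{4-[(tert-butyldimethylsilyl)oxy]phenyl}-4-oxocyclobut-2-en-1-olate (racemic) | [Li+].[O-]C1(c2ccc(O[Si](C)(C)C(C)(C)C)cc2)C(OCc2ccccc2)=C(OCc2ccccc2)C1=O | intermediate (not isolated)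
13 | 3-(benzyloxy)-4-{4-[(tert-butyldimethylsilyl)oxy]phenyl}cyclobut-3-ene-1,2-dione | O=C1C(=O)C(c2ccc(O[Si](C)(C)C(C)(C)C)cc2)=C1OCc1ccccc1 | intermediate
14 | 4-[(tert-butyldimethylsilyl)oxy]benzaldehyde | CC(C)(C)[Si](C)(C)Oc1ccc(C=O)cc1 | starting material
15 | (benzyloxymethyl)triphenylphosphonium chloride | [Cl-].c1ccc(COC[P+](c2ccccc2)(c2ccccc2)c2ccccc2)cc1 | starting material
16 | (benzyloxymethylene)triphenylphosphorane | c1ccc(COC=P(c2ccccc2)(c2ccccc2)c2ccccc2)cc1 | intermediate (not isolated)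
17 | 1-[2-(benzyloxy)ethenyl]-4-[(tert-butyldimethylsilyl)oxy]benzene (E/Z mixture) | CC(C)(C)[Si](C)(C)Oc1ccc(C=COCc2ccccc2)cc1 | intermediate
18 | 1-[2-(benzyloxy)-1,2-dibromoethyl]-4-[(tert-butyldimethylsilyl)oxy]benzene (diastereomer mixture) | CC(C)(C)[Si](C)(C)Oc1ccc(C(Br)C(Br)OCc2ccccc2)cc1 | intermediate (not isolated)
19 | 1-[(Z)-2-(benzyloxy)-1-bromoethenyl]-4-[(tert-butyldimethylsilyl)oxy]benzene (Br cis to OBn) | CC(C)(C)[Si](C)(C)Oc1ccc(/C(Br)=C/OCc2ccccc2)cc1 | intermediate
20 | [(E)-2-(benzyloxy)-1-{4-[(tert-butyldimethylsilyl)oxy]phenyl}ethenyl]lithium (Li cis to OBn) | CC(C)(C)[Si](C)(C)Oc1ccc(/C([Li])=C/OCc2ccccc2)cc1 | intermediate (not isolated)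
21 | lithium 2-(benzyloxy)-1-[(Z)-2-(benzyloxy)-1-Ar-ethenyl]-3-Ar-4-oxocyclobut-2-en-1-olate (racemic) | [Li+].[O-]C1(/C(c2ccc(O[Si](C)(C)C(C)(C)C)cc2)=C\OCc2ccccc2)C(OCc2ccccc2)=C(c2ccc(O[Si](C)(C)C(C)(C)C)cc2)C1=O | intermediate (not isolated)
22 | 3-(benzyloxy)-4-[(Z)-2-(benzyloxy)-1-Ar-ethenyl]-4-[(tert-butyldimethylsilyl)oxy]-2-Ar-cyclobut-2-en-1-one (racemic) | O=C1C(c2ccc(O[Si](C)(C)C(C)(C)C)cc2)=C(OCc2ccccc2)C1(O[Si](C)(C)C(C)(C)C)/C(c1ccc(O[Si](C)(C)C(C)(C)C)cc1)=C\OCc1ccccc1 | intermediate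
23 | (3Z,5Z)-3,6-bis(benzyloxy)-4-[(tert-butyldimethylsilyl)oxy]-2,5-bis-Ar-hexa-1,3,5-trien-1-one (dienylketene) | O=C=C(c1ccc(O[Si](C)(C)C(C)(C)C)cc1)/C(OCc1ccccc1)=C(O[Si](C)(C)C(C)(C)C)\C(c1ccc(O[Si](C)(C)C(C)(C)C)cc1)=C/OCc1ccccc1 | intermediate (not isolated)
24 | 3,6-bis(benzyloxy)-4-[(tert-butyldimethylsilyl)oxy]-2,5-bis-Ar-cyclohexa-2,4-dien-1-one (racemic) | O=C1C(c2ccc(O[Si](C)(C)C(C)(C)C)cc2)=C(OCc2ccccc2)C(O[Si](C)(C)C(C)(C)C)=C(c2ccc(O[Si](C)(C)C(C)(C)C)cc2)C1OCc1ccccc1 | intermediate (not isolated)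
25 | 3,6-bis(benzyloxy)-4-[(tert-butyldimethylsilyl)oxy]-2,5-bis{4-[(tert-butyldimethylsilyl)oxy]phenyl}phenol | Oc1c(-c2ccc(O[Si](C)(C)C(C)(C)C)cc2)c(OCc2ccccc2)c(O[Si](C)(C)C(C)(C)C)c(-c2ccc(O[Si](C)(C)C(C)(C)C)cc2)c1OCc1ccccc1 | intermediate
26 | 5-[(tert-butyldimethylsilyl)oxy]-3,6-bis{4-[(tert-butyldimethylsilyl)oxy]phenyl}benzene-1,2,4-triol | Oc1c(-c2ccc(O[Si](C)(C)C(C)(C)C)cc2)c(O)c(O[Si](C)(C)C(C)(C)C)c(-c2ccc(O[Si](C)(C)C(C)(C)C)cc2)c1O | intermediate
27 | 5-[(tert-butyldimethylsilyl)oxy]-3,6-bis{4-[(tert-butyldimethylsilyl)oxy]phenyl}benzene-1,2,4-triyl tris[(4S,5S)-4,5-epoxyhex-2-ynoate] | C[C@@H]1O[C@H]1C#CC(=O)Oc1c(-c2ccc(O[Si](C)(C)C(C)(C)C)cc2)c(OC(=O)C#C[C@@H]2O[C@H]2C)c(O[Si](C)(C)C(C)(C)C)c(-c2ccc(O[Si](C)(C)C(C)(C)C)cc2)c1OC(=O)C#C[C@@H]1O[C@H]1C | intermediate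
28 | 5-[(tert-butyldimethylsilyl)oxy]-3,6-bis{4-[(tert-butyldimethylsilyl)oxy]phenyl}benzene-1,2,4-triyl tris[(2Z,4S,5S)-4,5-epoxyhex-2-enoate] | C[C@@H]1O[C@H]1/C=C\C(=O)Oc1c(-c2ccc(O[Si](C)(C)C(C)(C)C)cc2)c(OC(=O)/C=C\[C@@H]2O[C@H]2C)c(O[Si](C)(C)C(C)(C)C)c(-c2ccc(O[Si](C)(C)C(C)(C)C)cc2)c1OC(=O)/C=C\[C@@H]1O[C@H]1C | intermediate
29 | 5-hydroxy-3,6-bis(4-hydroxyphenyl)benzene-1,2,4-triyl tris[(2Z,4S,5S)-4,5-epoxyhex-2-enoate] (CNP0278429.1) | C[C@@H]1O[C@H]1/C=C\C(=O)Oc1c(OC(=O)/C=C\[C@@H]2O[C@H]2C)c(-c2ccc(O)cc2)c(OC(=O)/C=C\[C@@H]2O[C@H]2C)c(O)c1-c1ccc(O)cc1 | target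

**Totals**
Total step count: 12. Longest linear sequence: 8 steps (14 → 29 through steps 5–12; equally 7 → 29 through steps 3, 4 and 7–12).

**Steps most likely to fail, with fallbacks**

Step 7. The β-alkoxyvinyllithium can lose lithium benzyloxide if any E-bromide is present, and silylation of the hindered tertiary alkoxide with a silyl triflate may be slow or may ionise the cyclobutenone. Fallback: setting out from 13 and 19, the same exchange and addition are quenched with aqueous NH4Cl instead of the silyl triflate, giving the free carbinol 3-(benzyloxy)-4-[(Z)-2-(benzyloxy)-1-Ar-ethenyl]-4-hydroxy-2-Ar-cyclobut-2-en-1-one F1. Heating it in degassed toluene at 110 °C (same ring opening and 6π closure) gives the symmetric hydroquinone 2,5-bis(benzyloxy)-3,6-bis{4-[(tert-butyldimethylsilyl)oxy]phenyl}benzene-1,4-diol F2. Its two hydroxyls are equivalent, so TBSCl (1.0 equiv) and imidazole in DMF give the mono-silyl ether statistically (recovered F2 is recycled), and the route is rejoined at 25.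

Step 11. Three alkynes must each stop at the Z-alkene without over-reduction or hydrogenolysis of the propargylic/allylic oxiranes. Fallback: setting out from 6, the single alkyne of the acid is semihydrogenated first (H2, Pd/CaCO3 poisoned with Pb(OAc)2, quinoline, EtOAc, 0 °C) to give (2Z,4S,5S)-4,5-epoxyhex-2-enoic acid F3. Because this acid can lactonise, it is used at once (3.6 equiv) in a three-fold Yamaguchi esterification of 26 (2,4,6-trichlorobenzoyl chloride, Et3N, THF; then 26 and DMAP in toluene at 0 °C), which comes back to the route at 28.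

Step 12. Fluoride or the liberated phenoxides may cleave the activated aryl esters, or the vinyl oxiranes may open. Fallback: setting out from 27, the order of the last two operations is reversed. The silyl ethers are removed at the more robust ynoate stage (HF·pyridine buffered with pyridine, THF, 0 °C → rt) to give 5-hydroxy-3,6-bis(4-hydroxyphenyl)benzene-1,2,4-triyl tris[(4S,5S)-4,5-epoxyhex-2-ynoate] F4. The same Lindlar semihydrogenation is then the last operation and comes back to the route at 29.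

Further compounds
F1 | step 7 | 3-(benzyloxy)-4-[(Z)-2-(benzyloxy)-1-{4-[(tert-butyldimethylsilyl)oxy]phenyl}ethenyl]-4-hydroxy-2-{4-[(tert-butyldimethylsilyl)oxy]phenyl}cyclobut-2-en-1-one (racemic) | O=C1C(c2ccc(O[Si](C)(C)C(C)(C)C)cc2)=C(OCc2ccccc2)C1(O)/C(c1ccc(O[Si](C)(C)C(C)(C)C)cc1)=C\OCc1ccccc1
F2 | step 7 | 2,5-bis(benzyloxy)-3,6-bis{4-[(tert-butyldimethylsilyl)oxy]phenyl}benzene-1,4-diol | Oc1c(-c2ccc(O[Si](C)(C)C(C)(C)C)cc2)c(OCc2ccccc2)c(O)c(-c2ccc(O[Si](C)(C)C(C)(C)C)cc2)c1OCc1ccccc1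
F3 | step 11 | (2Z,4S,5S)-4,5-epoxyhex-2-enoic acid | C[C@@H]1O[C@H]1/C=C\C(=O)O
F4 | step 12 | 5-hydroxy-3,6-bis(4-hydroxyphenyl)benzene-1,2,4-triyl tris[(4S,5S)-4,5-epoxyhex-2-ynoate] | C[C@@H]1O[C@H]1C#CC(=O)Oc1c(-c2ccc(O)cc2)c(OC(=O)C#C[C@@H]2O[C@H]2C)c(O)c(-c2ccc(O)cc2)c1OC(=O)C#C[C@@H]1O[C@H]1C
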